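**Retrosynthetic overview**
1. The 22-membered lactone is the only ring. It is closed by Yamaguchi macrolactonisation (C21–O to C1) of a seco acid that still carries C4≡C5 and C8≡C9 as alkynes; the two (Z)-olefins are unveiled last by Zn(Cu/Ag) semireduction, after desilylation.
2. Seco acid ⇒ Sonogashira coupling (C7–C8) of chloroenyne acid fragment C (C1–C7) with a C8–C23 terminal alkyne.
3. C8–C23 ⇒ Sonogashira coupling (C13–C14) of (Z)-vinyl iodide fragment B (C8–C13) with alkyne fragment A (C14–C23), then enyne → (12Z,14Z)-diene with Zn(Cu/Ag).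
4. Fragment A ⇒ Mukaiyama aldol (C20–C21) of an anti-aldol-derived aryl aldehyde with a citronellene-derived alkynyl methyl ketone, then 1,3-syn reduction (C19).
5. Fragment B from propargyl alcohol (carbomagnesiation/iodination, asymmetric propargylation); fragment C from 3-(trimethylsilyl)propynal, a stabilised ylide and (Z)-1,2-dichloroethene.

Assumption: (R)-β-citronellene, (R)-4-benzyl-3-propanoyl-oxazolidin-2-one, (+)-Ipc2BOMe, the Ohira–Bestmann reagent and 3-(trimethylsilyl)propynal are bought. The two stereochemical assignments that rest on reagent antipode (steps 2 and 18) follow the accepted models and should be confirmed on first scale-up.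
Conventions: TBS = tert-butyldimethylsilyl, TIPS = triisopropylsilyl, TMS = trimethylsilyl, PMB = 4-methoxybenzyl. C-locants in the "Why" lines follow the target (C1 = lactone carbonyl, C21 = lactone carbinol, C23 = benzylic carbinol).

**Fragment A, aryl aldehyde (C21–C23)**

Step 1
Reactants: 1 3-hydroxybenzaldehyde
Product: 2 3-(TIPSO)benzaldehyde
Conditions: TIPSCl, imidazole, DMF, 0 °C → rt
Reagents that add atoms: triisopropylsilyl chloride, CC(C)[Si](Cl)(C(C)C)C(C)C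
Why: Silyl ether formation; the bulky aryl TIPS ether tolerates the later Lewis acid and K2CO3/MeOH steps and is removed by fluoride at the end.

Step 2
Reactants: 2 3-(TIPSO)benzaldehyde; 3 (R)-4-benzyl-3-propanoyl-1,3-oxazolidin-2-one
Product: 5 (R)-4-benzyl-3-{(2S,3R)-3-hydroxy-2-methyl-3-[3-(TIPSO)phenyl]propanoyl}-1,3-oxazolidin-2-one, via TMS ether 4 (not isolated)
Conditions: MgCl2 (0.2 equiv), Et3N, TMSCl, EtOAc, rt, 24 h; then TFA (cat.), MeOH, rt
Reagents that add atoms: none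
Why: Evans MgCl2-catalysed anti-aldol addition, in which the magnesium-chelated (Z)-enolate of the (R)-imide is attacked on the face away from the benzyl group through a boat transition state, setting C22 and C23 in the anti relationship, before acidic methanol cleaves the TMS ether.

Step 3
Reactants: 5 anti-aldol adduct
Product: 6 (R)-4-benzyl-3-{(2S,3R)-3-(TBSO)-2-methyl-3-[3-(TIPSO)phenyl]propanoyl}-1,3-oxazolidin-2-one
Conditions: TBSOTf, 2,6-lutidine, CH2Cl2, 0 °C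
Reagents that add atoms: tert-butyldimethylsilyl triflate, CC(C)(C)[Si](C)(C)OS(=O)(=O)C(F)(F)F
Why: Silyl ether formation with the reactive triflate caps the hindered benzylic C23 hydroxyl as a non-chelating group needed for the later open-transition-state aldol.

Step 4
Reactants: 6 silylated imide
Product: 7 (2R,3R)-3-(TBSO)-2-methyl-3-[3-(TIPSO)phenyl]propan-1-ol
Conditions: LiBH4, MeOH (1 equiv), Et2O, 0 °C
Reagents that add atoms: none
Why: Reductive cleavage of the N-acyl oxazolidinone by hydride gives the primary alcohol without touching C22 and returns the auxiliary.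

Step 5
Reactants: 7 primary alcohol
Product: 8 (2S,3R)-3-(TBSO)-2-methyl-3-[3-(TIPSO)phenyl]propanal
Conditions: Dess–Martin periodinane, NaHCO3, CH2Cl2, 0 °C → rt
Reagents that add atoms: none
Why: Dess–Martin oxidation gives the α-methyl aldehyde under buffered conditions that do not epimerise C22.

**Fragment A, alkynyl ketone (C14–C20)**

Step 6
Reactants: 9 (R)-3,7-dimethylocta-1,6-diene ((R)-β-citronellene)
Product: 11 (R)-4-methylhex-5-enal, via ozonide 10 (not isolated)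
Conditions: O3, CH2Cl2, −78 °C, Sudan Red 7B end-point; then PPh3, −78 °C → rt
Reagents that add atoms: ozone, [O-][O+]=O
Why: Chemoselective ozonolysis cleaves the electron-rich trisubstituted alkene well before the vinyl group, and C16 is taken unchanged from the chiral pool.

Step 7
Reactants: 11 (R)-4-methylhex-5-enal
Product: 12 (5R)-5-methylhept-6-en-2-ol (both C2 epimers)
Conditions: MeMgBr, Et2O, −78 → 0 °C
Reagents that add atoms: methylmagnesium bromide, C[Mg]Br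
Why: Grignard addition installs C20; the carbinol epimers converge at the ketone in step 10.

Step 8
Reactants: 12 (5R)-5-methylhept-6-en-2-ol
Product: 15 (3R)-3,6-dimethyltetrahydro-2H-pyran-2-ol (lactol epimers), via ozonide 13 (not isolated), via hydroxy aldehyde 14 (not isolated)
Conditions: O3, CH2Cl2, −78 °C; then PPh3, −78 °C → rt
Reagents that add atoms: ozone, [O-][O+]=O
Why: Ozonolysis of the remaining vinyl group unmasks the C15 aldehyde, which closes spontaneously to the six-membered lactol and so shields the adjacent C16 centre from enolisation.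

Step 9
Reactants: 15 lactol
Product: 16 (5R)-5-methylhept-6-yn-2-ol
Conditions: dimethyl (1-diazo-2-oxopropyl)phosphonate, K2CO3, MeOH, 0 °C → rt
Reagents that add atoms: Ohira–Bestmann reagent, COP(=O)(OC)C(=[N+]=[N-])C(C)=O
Why: Seyferth–Gilbert homologation (Ohira–Bestmann variant) intercepts the open hydroxy aldehyde and gives the terminal alkyne under mild carbonate conditions that retain C16.

Step 10
Reactants: 16 (5R)-5-methylhept-6-yn-2-ol
Product: 17 (R)-5-methylhept-6-yn-2-one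
Conditions: Dess–Martin periodinane, NaHCO3, CH2Cl2, rt
Reagents that add atoms: none
Why: Dess–Martin oxidation converts both carbinol epimers to the single methyl ketone.

Step 11
Reactants: 17 (R)-5-methylhept-6-yn-2-one
Product: 19 (R)-trimethyl{[5-methyl-7-(trimethylsilyl)hept-1-en-6-yn-2-yl]oxy}silane, via dilithio enolate-acetylide 18 (not isolated)
Conditions: LiN(iPr)2 (2.2 equiv), THF, −78 °C; then TMSCl (2.5 equiv), −78 → 0 °C
Reagents that add atoms: trimethylsilyl chloride, C[Si](C)(C)Cl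
Why: Kinetic enolate formation on the methyl side with concurrent acetylide formation, then O- and C-silylation, gives the terminal enol silane and masks the alkyne.

**Fragment A, union and adjustment**

Step 12
Reactants: 8 (2S,3R)-3-(TBSO)-2-methyl-3-[3-(TIPSO)phenyl]propanal; 19 enol silane
Product: 20 (1R,2R,3S,8R)-1-(TBSO)-3-hydroxy-2,8-dimethyl-1-[3-(TIPSO)phenyl]-10-(trimethylsilyl)dec-9-yn-5-one
Conditions: BF3·OEt2, CH2Cl2, −78 °C; aq. NaHCO3
Reagents that add atoms: none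
Why: Mukaiyama aldol addition through an open transition state, in which Felkin–Anh control from the C22 methyl and 1,3-anti induction from the C23 silyloxy group reinforce each other in this anti-configured aldehyde, sets C21 syn to C22-Me and anti to C23-O.

Step 13
Reactants: 20 β-hydroxy ketone
Product: 22 (1R,2R,3S,5S,8R)-1-(TBSO)-2,8-dimethyl-1-[3-(TIPSO)phenyl]-10-(trimethylsilyl)dec-9-yne-3,5-diol, via diethylboron chelate 21 (not isolated)
Conditions: Et2BOMe, THF/MeOH (4:1), −78 °C; then NaBH4, −78 °C; MeOH co-evaporation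
Reagents that add atoms: none
Why: Narasaka–Prasad reduction, in which hydride adds axially to the six-membered boron chelate, sets C19 as the 1,3-syn diol.

Step 14
Reactants: 22 syn-diol
Product: 23 (1R,2R,3S,5S,8R)-1,5-bis(TBSO)-2,8-dimethyl-1-[3-(TIPSO)phenyl]-10-(trimethylsilyl)dec-9-yn-3-ol
Conditions: TBSCl (1.1 equiv), imidazole, DMF, 0 °C
Reagents that add atoms: tert-butyldimethylsilyl chloride, CC(C)(C)[Si](C)(C)Cl
Why: Site-selective silyl ether formation, because the C19 hydroxyl between two CH2 groups reacts much faster than the C21 hydroxyl shielded by the C22 methyl branch and the C23 OTBS/aryl group.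

Step 15
Reactants: 23 mono-TBS diol
Product: 24 (1R,2R,3S,5S,8R)-1,5-bis(TBSO)-2,8-dimethyl-1-[3-(TIPSO)phenyl]dec-9-yn-3-ol (fragment A)
Conditions: K2CO3 (0.3 equiv), MeOH, 0 °C → rt, 1 h
Reagents that add atoms: none
Why: Base-catalysed protodesilylation of the alkynylsilane frees the C14 alkyne, while the hindered aryl TIPS ether and the TBS ethers survive brief methanolic carbonate.

**Fragment B (C8–C13)**

Step 16
Reactants: 25 prop-2-yn-1-ol
Product: 27 (Z)-3-iodo-2-methylprop-2-en-1-ol, via alkenylmagnesium alkoxide 26 (not isolated)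
Conditions: MeMgBr (3 equiv), CuI (0.1 equiv), THF/Et2O, −10 °C → rt; then I2, −40 → 0 °C
Reagents that add atoms: methylmagnesium bromide, C[Mg]Br; iodine, II
Why: Copper-catalysed anti-carbomagnesiation of the propargylic alkoxide places magnesium cis to the CH2O group, and iodination with retention fixes the (Z)-trisubstituted C12=C13 geometry.

Step 17
Reactants: 27 (Z)-3-iodo-2-methylprop-2-en-1-ol
Product: 28 (Z)-3-iodo-2-methylprop-2-enal
Conditions: MnO2, CH2Cl2, rt, dark; used crude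
Reagents that add atoms: none
Why: Allylic oxidation on neutral MnO2 gives the enal without isomerising the (Z)-iodoalkene.

Step 18
Reactants: 28 (Z)-3-iodo-2-methylprop-2-enal
Product: 30 (1Z,3R)-1-iodo-2-methylhex-1-en-5-yn-3-ol, via diisopinocampheylborinate 29 (not isolated)
Conditions: (+)-Ipc2BOMe (from (−)-α-pinene), C3H3MgBr (allenylmagnesium bromide), Et2O, −78 °C; then 28, −100 → −78 °C; then NaOH, H2O2, 0 °C
Reagents that add atoms: allenylmagnesium bromide, C=C=C[Mg]Br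
Why: Brown-type asymmetric allenylboration (propargylation), in which the B-allenyl borane of the (−)-α-pinene series adds SE2′ through a chair transition state to the Re face of the enal (the mirror image of the Si-face selectivity of the (+)-α-pinene series with α-methyl enals), sets C11 as R.

Step 19
Reactants: 30 homopropargylic alcohol
Product: 31 tert-butyl{[(1Z,3R)-1-iodo-2-methylhex-1-en-5-yn-3-yl]oxy}dimethylsilane
Conditions: TBSOTf, 2,6-lutidine, CH2Cl2, −78 → 0 °C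
Reagents that add atoms: tert-butyldimethylsilyl triflate, CC(C)(C)[Si](C)(C)OS(=O)(=O)C(F)(F)F
Why: Silyl ether formation protects the C11 hydroxyl.

Step 20
Reactants: 31 TBS ether
Product: 33 tert-butyl{[(1Z,3R)-1-iodo-2-methyl-6-(trimethylsilyl)hex-1-en-5-yn-3-yl]oxy}dimethylsilane (fragment B), via lithium acetylide 32 (not isolated)
Conditions: LiN(iPr)2 (1.05 equiv), THF, −78 °C; then TMSCl, −78 → 0 °C
Reagents that add atoms: trimethylsilyl chloride, C[Si](C)(C)Cl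
Why: Deprotonation and C-silylation of the terminal alkyne (the iodoalkene has no β-hydrogen to eliminate) masks C8 so that only the vinyl iodide reacts in the next coupling.

**Union of fragments A and B**

Step 21
Reactants: 24 fragment A alkyne; 33 fragment B vinyl iodide
Product: 34 (1R,2R,3S,5S,8R,11Z,13R)-1,5,13-tris(TBSO)-2,8,12-trimethyl-1-[3-(TIPSO)phenyl]-16-(trimethylsilyl)hexadec-11-ene-9,15-diyn-3-ol
Conditions: PdCl2(PPh3)2 (5 mol %), CuI (10 mol %), iPr2NH, THF, rt, degassed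
Reagents that add atoms: none
Why: Sonogashira coupling forms C13–C14 with retention of the (Z)-olefin geometry and tolerates the free C21 hydroxyl and the silylalkyne.

Step 22
Reactants: 34 enyne
Product: 35 (1R,2R,3S,5S,8R,9Z,11Z,13R)-1,5,13-tris(TBSO)-2,8,12-trimethyl-1-[3-(TIPSO)phenyl]-16-(trimethylsilyl)hexadeca-9,11-dien-15-yn-3-ol
Conditions: Zn dust activated with Cu(OAc)2 and AgNO3 (Zn(Cu/Ag) couple), MeOH/H2O/THF, 40 °C
Reagents that add atoms: none
Why: Boland reduction is a cis-semireduction specific for conjugated alkynes, so it gives the (12Z,14Z)-diene and leaves the isolated silylalkyne untouched.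

Step 23
Reactants: 35 (Z,Z)-diene
Product: 36 (1R,2R,3S,5S,8R,9Z,11Z,13R)-1,5,13-tris(TBSO)-2,8,12-trimethyl-1-[3-(TIPSO)phenyl]hexadeca-9,11-dien-15-yn-3-ol
Conditions: K2CO3 (0.3 equiv), MeOH/THF, 0 °C → rt
Reagents that add atoms: none
Why: Base-catalysed protodesilylation frees the C8 alkyne for the second coupling.

**Fragment C (C1–C7)**

Step 24
Reactants: 37 3-(trimethylsilyl)prop-2-ynal; 38 methyl 2-(triphenyl-λ5-phosphanylidene)propanoate
Product: 39 methyl (E)-2-methyl-5-(trimethylsilyl)pent-2-en-4-ynoate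
Conditions: CH2Cl2, 0 °C → rt
Reagents that add atoms: none
Why: Wittig olefination with the stabilised α-methyl ylide gives the (E)-trisubstituted enoate (C2=C3).

Step 25
Reactants: 39 silyl enynoate
Product: 40 (E)-2-methylpent-2-en-4-ynoic acid
Conditions: LiOH·H2O (3 equiv), THF/H2O, rt; then 1 M HCl to pH 3
Reagents that add atoms: lithium hydroxide, [Li+].[OH-]
Why: Saponification and hydroxide-induced protodesilylation occur in one operation, so the later chloroenyne never meets hydroxide.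

Step 26
Reactants: 40 (E)-2-methylpent-2-en-4-ynoic acid; 41 (Z)-1,2-dichloroethene
Product: 42 (2E,6Z)-7-chloro-2-methylhepta-2,6-dien-4-ynoic acid (fragment C)
Conditions: Pd(PPh3)4 (5 mol %), CuI (10 mol %), n-BuNH2 (3 equiv), 41 (6 equiv), THF, rt; acidic work-up
Reagents that add atoms: none
Why: Sonogashira coupling with excess dichloroethene gives the mono-coupled chloroenyne with retention of the cis geometry (C6=C7), the acid reacting as its ammonium carboxylate.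

**Endgame**

Step 27
Reactants: 36 C8–C23 alkyne; 42 fragment C acid
Product: 43 (2E,6Z,11R,12Z,14Z,16R,19S,21S,22R,23R)-11,19,23-tris(TBSO)-21-hydroxy-2,12,16,22-tetramethyl-23-[3-(TIPSO)phenyl]tricosa-2,6,12,14-tetraene-4,8-diynoic acid (seco acid)
Conditions: Pd(PPh3)4 (10 mol %), CuI (20 mol %), n-BuNH2, THF, rt, degassed; pH 4 work-up
Reagents that add atoms: none
Why: Sonogashira coupling of the activated (Z)-chloroenyne forms C7–C8 with retention and delivers the seco acid directly, with no ester hydrolysis in the presence of the aryl silyl ether.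

Step 28
Reactants: 43 seco acid
Product: 45 (3E,7Z,12R,13Z,15Z,17R,20S,22S)-12,20-bis(TBSO)-22-{(1R,2R)-1-(TBSO)-1-[3-(TIPSO)phenyl]propan-2-yl}-3,13,17-trimethyl-1-oxacyclodocosa-3,7,13,15-tetraene-5,9-diyn-2-one, via mixed anhydride 44 (not isolated)
Conditions: 2,4,6-Cl3C6H2COCl, Et3N, THF, rt, 2 h; then syringe-pump addition to DMAP (10 equiv), toluene, 40 °C, final 1 mM
Reagents that add atoms: none
Why: Yamaguchi macrolactonisation, in which DMAP transfers the acyl group of the mixed anhydride to C21–OH, the only free hydroxyl, at high dilution, closes the 22-membered ring on a chain pre-bent by the (Z)-enediyne and the (Z,Z)-diene.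

Step 29
Reactants: 45 tetrasilylated macrolactone
Product: 47 (3E,7Z,12R,13Z,15Z,17R,20S,22S)-12,20-dihydroxy-22-[(1R,2S)-1-hydroxy-1-(3-hydroxyphenyl)propan-2-yl]-3,13,17-trimethyl-1-oxacyclodocosa-3,7,13,15-tetraene-5,9-diyn-2-one, via free phenol 46 (not isolated)
Conditions: Bu4NF/AcOH (1:1, 1.5 equiv), THF, 0 °C, 30 min; then HF·pyridine, pyridine, THF, 0 °C → rt
Reagents that add atoms: none
Why: Fluoride-mediated desilylation under buffered, non-basic conditions removes the aryl TIPS ether and then the three TBS ethers without acyl migration of the lactone to the neighbouring hydroxyls.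

Step 30
Reactants: 47 dienediyne macrolactone tetraol
Product: 48 CNP0073615.1, (3E,5Z,7Z,9Z,12R,13Z,15Z,17R,20S,22S)-12,20-dihydroxy-22-[(1R,2S)-1-hydroxy-1-(3-hydroxyphenyl)propan-2-yl]-3,13,17-trimethyl-1-oxacyclodocosa-3,5,7,9,13,15-hexaen-2-one
Conditions: Zn dust activated with Cu(OAc)2 and AgNO3 (Zn(Cu/Ag) couple), MeOH/H2O (1:1), rt, dark, argon; filtration, cold reversed-phase HPLC
Reagents that add atoms: none
Why: Boland reduction converts both conjugated alkynes (C4≡C5, C8≡C9) into (Z)-alkenes without over-reduction or touching the enoate, revealing the sensitive (2E,4Z,6Z,8Z)-tetraene only in the last step.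

**Compound list**
1 | 3-hydroxybenzaldehyde | O=Cc1cccc(O)c1 | starting material
2 | 3-(TIPSO)benzaldehyde | O=Cc1cccc(O[Si](C(C)C)(C(C)C)C(C)C)c1 | intermediate
3 | (R)-4-benzyl-3-propanoyl-1,3-oxazolidin-2-one | CCC(=O)N1[C@H](Cc2ccccc2)COC1=O | starting material
4 | (R)-4-benzyl-3-{(2S,3R)-2-methyl-3-(TMSO)-3-[3-(TIPSO)phenyl]propanoyl}-1,3-oxazolidin-2-one (not isolated) | O=C(N1[C@H](Cc2ccccc2)COC1=O)[C@@H](C)[C@@H](O[Si](C)(C)C)c1cccc(O[Si](C(C)C)(C(C)C)C(C)C)c1 | intermediate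
5 | (R)-4-benzyl-3-{(2S,3R)-3-hydroxy-2-methyl-3-[3-(TIPSO)phenyl]propanoyl}-1,3-oxazolidin-2-one | O=C(N1[C@H](Cc2ccccc2)COC1=O)[C@@H](C)[C@@H](O)c1cccc(O[Si](C(C)C)(C(C)C)C(C)C)c1 | intermediate
6 | (R)-4-benzyl-3-{(2S,3R)-3-(TBSO)-2-methyl-3-[3-(TIPSO)phenyl]propanoyl}-1,3-oxazolidin-2-one | O=C(N1[C@H](Cc2ccccc2)COC1=O)[C@@H](C)[C@@H](O[Si](C)(C)C(C)(C)C)c1cccc(O[Si](C(C)C)(C(C)C)C(C)C)c1 | intermediate
7 | (2R,3R)-3-(TBSO)-2-methyl-3-[3-(TIPSO)phenyl]propan-1-ol | OC[C@@H](C)[C@@H](O[Si](C)(C)C(C)(C)C)c1cccc(O[Si](C(C)C)(C(C)C)C(C)C)c1 | intermediate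
8 | (2S,3R)-3-(TBSO)-2-methyl-3-[3-(TIPSO)phenyl]propanal | O=C[C@@H](C)[C@@H](O[Si](C)(C)C(C)(C)C)c1cccc(O[Si](C(C)C)(C(C)C)C(C)C)c1 | intermediate
9 | (R)-3,7-dimethylocta-1,6-diene ((R)-β-citronellene) | C=C[C@H](C)CCC=C(C)C | starting material
10 | 3,3-dimethyl-5-[(3R)-3-methylpent-4-en-1-yl]-1,2,4-trioxolane (not isolated) | C=C[C@H](C)CCC1OOC(C)(C)O1 | intermediate
11 | (R)-4-methylhex-5-enal | C=C[C@H](C)CCC=O | intermediate
12 | (5R)-5-methylhept-6-en-2-ol (C2 epimers) | C=C[C@H](C)CCC(C)O | intermediate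
13 | 3-[(2R)-5-hydroxyhexan-2-yl]-1,2,4-trioxolane (not isolated) | CC(O)CC[C@@H](C)C1OCOO1 | intermediate
14 | (2R)-5-hydroxy-2-methylhexanal (not isolated) | CC(O)CC[C@@H](C)C=O | intermediate
15 | (3R)-3,6-dimethyltetrahydro-2H-pyran-2-ol (lactol epimers) | CC1CC[C@@H](C)C(O)O1 | intermediate
16 | (5R)-5-methylhept-6-yn-2-ol | C#C[C@H](C)CCC(C)O | intermediate
17 | (R)-5-methylhept-6-yn-2-one | C#C[C@H](C)CCC(C)=O | intermediate
18 | dilithio enolate-acetylide of 17 (not isolated) | [Li]C#C[C@H](C)CCC(=C)O[Li] | intermediate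
19 | (R)-trimethyl{[5-methyl-7-(trimethylsilyl)hept-1-en-6-yn-2-yl]oxy}silane | C[Si](C)(C)C#C[C@H](C)CCC(=C)O[Si](C)(C)C | intermediate
20 | (1R,2R,3S,8R)-1-(TBSO)-3-hydroxy-2,8-dimethyl-1-[3-(TIPSO)phenyl]-10-(trimethylsilyl)dec-9-yn-5-one | C[Si](C)(C)C#C[C@H](C)CCC(=O)C[C@@H]([C@@H](C)[C@@H](O[Si](C)(C)C(C)(C)C)c1cccc(O[Si](C(C)C)(C(C)C)C(C)C)c1)O | intermediate
21 | 3-O-diethylboryl chelate of 20 (not isolated) | C[Si](C)(C)C#C[C@H](C)CCC(=O)C[C@@H]([C@@H](C)[C@@H](O[Si](C)(C)C(C)(C)C)c1cccc(O[Si](C(C)C)(C(C)C)C(C)C)c1)OB(CC)CC | intermediate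
22 | (1R,2R,3S,5S,8R)-1-(TBSO)-2,8-dimethyl-1-[3-(TIPSO)phenyl]-10-(trimethylsilyl)dec-9-yne-3,5-diol | C[Si](C)(C)C#C[C@H](C)CC[C@H](O)C[C@@H]([C@@H](C)[C@@H](O[Si](C)(C)C(C)(C)C)c1cccc(O[Si](C(C)C)(C(C)C)C(C)C)c1)O | intermediate
23 | (1R,2R,3S,5S,8R)-1,5-bis(TBSO)-2,8-dimethyl-1-[3-(TIPSO)phenyl]-10-(trimethylsilyl)dec-9-yn-3-ol | C[Si](C)(C)C#C[C@H](C)CC[C@H](O[Si](C)(C)C(C)(C)C)C[C@@H]([C@@H](C)[C@@H](O[Si](C)(C)C(C)(C)C)c1cccc(O[Si](C(C)C)(C(C)C)C(C)C)c1)O | intermediate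
24 | (1R,2R,3S,5S,8R)-1,5-bis(TBSO)-2,8-dimethyl-1-[3-(TIPSO)phenyl]dec-9-yn-3-ol (fragment A) | C#C[C@H](C)CC[C@H](O[Si](C)(C)C(C)(C)C)C[C@@H]([C@@H](C)[C@@H](O[Si](C)(C)C(C)(C)C)c1cccc(O[Si](C(C)C)(C(C)C)C(C)C)c1)O | intermediate
25 | prop-2-yn-1-ol | C#CCO | starting material
26 | (Z)-[3-(bromomagnesiooxy)-2-methylprop-1-en-1-yl]magnesium bromide (not isolated) | C/C(=C/[Mg]Br)CO[Mg]Br | intermediate
27 | (Z)-3-iodo-2-methylprop-2-en-1-ol | C/C(=C/I)CO | intermediate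
28 | (Z)-3-iodo-2-methylprop-2-enal | C/C(=C/I)C=O | intermediate
29 | (1Z,3R)-1-iodo-2-methylhex-1-en-5-yn-3-yl diisopinocampheylborinate (not isolated) | C/C(=C/I)[C@@H](CC#C)OB([C@H]1C[C@H]2C[C@@H]([C@@H]1C)C2(C)C)[C@H]1C[C@H]2C[C@@H]([C@@H]1C)C2(C)C | intermediate
30 | (1Z,3R)-1-iodo-2-methylhex-1-en-5-yn-3-ol | C/C(=C/I)[C@H](O)CC#C | intermediate
31 | tert-butyl{[(1Z,3R)-1-iodo-2-methylhex-1-en-5-yn-3-yl]oxy}dimethylsilane | C/C(=C/I)[C@H](O[Si](C)(C)C(C)(C)C)CC#C | intermediate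
32 | lithium acetylide of 31 (not isolated) | C/C(=C/I)[C@H](O[Si](C)(C)C(C)(C)C)CC#C[Li] | intermediate
33 | tert-butyl{[(1Z,3R)-1-iodo-2-methyl-6-(trimethylsilyl)hex-1-en-5-yn-3-yl]oxy}dimethylsilane (fragment B) | C/C(=C/I)[C@H](O[Si](C)(C)C(C)(C)C)CC#C[Si](C)(C)C | intermediate
34 | (1R,2R,3S,5S,8R,11Z,13R)-1,5,13-tris(TBSO)-2,8,12-trimethyl-1-[3-(TIPSO)phenyl]-16-(trimethylsilyl)hexadec-11-ene-9,15-diyn-3-ol | C[Si](C)(C)C#CC[C@@H](O[Si](C)(C)C(C)(C)C)/C(C)=C\C#C[C@H](C)CC[C@H](O[Si](C)(C)C(C)(C)C)C[C@@H]([C@@H](C)[C@@H](O[Si](C)(C)C(C)(C)C)c1cccc(O[Si](C(C)C)(C(C)C)C(C)C)c1)O | intermediate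
35 | (1R,2R,3S,5S,8R,9Z,11Z,13R)-1,5,13-tris(TBSO)-2,8,12-trimethyl-1-[3-(TIPSO)phenyl]-16-(trimethylsilyl)hexadeca-9,11-dien-15-yn-3-ol | C[Si](C)(C)C#CC[C@@H](O[Si](C)(C)C(C)(C)C)/C(C)=C\C=C/[C@H](C)CC[C@H](O[Si](C)(C)C(C)(C)C)C[C@@H]([C@@H](C)[C@@H](O[Si](C)(C)C(C)(C)C)c1cccc(O[Si](C(C)C)(C(C)C)C(C)C)c1)O | intermediate
36 | (1R,2R,3S,5S,8R,9Z,11Z,13R)-1,5,13-tris(TBSO)-2,8,12-trimethyl-1-[3-(TIPSO)phenyl]hexadeca-9,11-dien-15-yn-3-ol | C#CC[C@@H](O[Si](C)(C)C(C)(C)C)/C(C)=C\C=C/[C@H](C)CC[C@H](O[Si](C)(C)C(C)(C)C)C[C@@H]([C@@H](C)[C@@H](O[Si](C)(C)C(C)(C)C)c1cccc(O[Si](C(C)C)(C(C)C)C(C)C)c1)O | intermediate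
37 | 3-(trimethylsilyl)prop-2-ynal | C[Si](C)(C)C#CC=O | starting material
38 | methyl 2-(triphenyl-λ5-phosphanylidene)propanoate | COC(=O)C(C)=P(c1ccccc1)(c1ccccc1)c1ccccc1 | starting material
39 | methyl (E)-2-methyl-5-(trimethylsilyl)pent-2-en-4-ynoate | COC(=O)/C(C)=C/C#C[Si](C)(C)C | intermediate
40 | (E)-2-methylpent-2-en-4-ynoic acid | OC(=O)/C(C)=C/C#C | intermediate
41 | (Z)-1,2-dichloroethene | Cl/C=C\Cl | starting material
42 | (2E,6Z)-7-chloro-2-methylhepta-2,6-dien-4-ynoic acid (fragment C) | OC(=O)/C(C)=C/C#C/C=C\Cl | intermediate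
43 | (2E,6Z,11R,12Z,14Z,16R,19S,21S,22R,23R)-11,19,23-tris(TBSO)-21-hydroxy-2,12,16,22-tetramethyl-23-[3-(TIPSO)phenyl]tricosa-2,6,12,14-tetraene-4,8-diynoic acid (seco acid) | OC(=O)/C(C)=C/C#C/C=C\C#CC[C@@H](O[Si](C)(C)C(C)(C)C)/C(C)=C\C=C/[C@H](C)CC[C@H](O[Si](C)(C)C(C)(C)C)C[C@@H]([C@@H](C)[C@@H](O[Si](C)(C)C(C)(C)C)c1cccc(O[Si](C(C)C)(C(C)C)C(C)C)c1)O | intermediate
44 | mixed anhydride of 43 with 2,4,6-trichlorobenzoic acid (not isolated) | O=C(OC(=O)/C(C)=C/C#C/C=C\C#CC[C@@H](O[Si](C)(C)C(C)(C)C)/C(C)=C\C=C/[C@H](C)CC[C@H](O[Si](C)(C)C(C)(C)C)C[C@@H]([C@@H](C)[C@@H](O[Si](C)(C)C(C)(C)C)c1cccc(O[Si](C(C)C)(C(C)C)C(C)C)c1)O)c1c(Cl)cc(Cl)cc1Cl | intermediate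
45 | (3E,7Z,12R,13Z,15Z,17R,20S,22S)-12,20-bis(TBSO)-22-{(1R,2R)-1-(TBSO)-1-[3-(TIPSO)phenyl]propan-2-yl}-3,13,17-trimethyl-1-oxacyclodocosa-3,7,13,15-tetraene-5,9-diyn-2-one | C/C1=C/C=C\[C@H](C)CC[C@H](O[Si](C)(C)C(C)(C)C)C[C@@H]([C@@H](C)[C@@H](O[Si](C)(C)C(C)(C)C)c2cccc(O[Si](C(C)C)(C(C)C)C(C)C)c2)OC(=O)/C(C)=C/C#C/C=C\C#CC[C@H]1O[Si](C)(C)C(C)(C)C | intermediate
46 | (3E,7Z,12R,13Z,15Z,17R,20S,22S)-12,20-bis(TBSO)-22-[(1R,2R)-1-(TBSO)-1-(3-hydroxyphenyl)propan-2-yl]-3,13,17-trimethyl-1-oxacyclodocosa-3,7,13,15-tetraene-5,9-diyn-2-one (not isolated) | C/C1=C/C=C\[C@H](C)CC[C@H](O[Si](C)(C)C(C)(C)C)C[C@@H]([C@@H](C)[C@@H](O[Si](C)(C)C(C)(C)C)c2cccc(O)c2)OC(=O)/C(C)=C/C#C/C=C\C#CC[C@H]1O[Si](C)(C)C(C)(C)C | intermediate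
47 | (3E,7Z,12R,13Z,15Z,17R,20S,22S)-12,20-dihydroxy-22-[(1R,2S)-1-hydroxy-1-(3-hydroxyphenyl)propan-2-yl]-3,13,17-trimethyl-1-oxacyclodocosa-3,7,13,15-tetraene-5,9-diyn-2-one | C/C1=C/C=C\[C@H](C)CC[C@H](O)C[C@@H]([C@@H](C)[C@@H](O)c2cccc(O)c2)OC(=O)/C(C)=C/C#C/C=C\C#CC[C@H]1O | intermediate
48 | CNP0073615.1, (3E,5Z,7Z,9Z,12R,13Z,15Z,17R,20S,22S)-12,20-dihydroxy-22-[(1R,2S)-1-hydroxy-1-(3-hydroxyphenyl)propan-2-yl]-3,13,17-trimethyl-1-oxacyclodocosa-3,5,7,9,13,15-hexaen-2-one | C/C1=C/C=C\[C@H](C)CC[C@H](O)C[C@@H]([C@@H](C)[C@@H](O)c2cccc(O)c2)OC(=O)/C(C)=C/C=C\C=C/C=C\C[C@H]1O | target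

**Totals**
Total step count: 30.
Longest linear sequence: 17 steps (9 → 48 through steps 6–15, 21–23 and 27–30).

**Three steps most likely to fail, with fallbacks**

Step 14 (site-selective silylation of diol 22). If the two secondary hydroxyls are not distinguished well enough, the differentiation is moved back to β-hydroxy ketone 20, where C21–OH is the only hydroxyl. Compound 20 is capped with PMB trichloroacetimidate and catalytic La(OTf)3 in toluene to give the (1R,2R,3S,8R)-3-(PMBO) ketone F1. The C19 ketone is then reduced under chelation control (LiAlH4/LiI, Et2O, −78 °C; lithium bridges the ketone and the PMB ether oxygen, so hydride gives the 1,3-syn alcohol) to the (5S)-alcohol F2. Silylation with TBSOTf and 2,6-lutidine gives the 1,5-bis(TBSO) PMB ether F3, and DDQ in CH2Cl2/pH 7 buffer removes the PMB group. This detour sets out from 20, replaces steps 13 and 14, and comes back to the route at 23.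

Step 28 (macrolactonisation onto the hindered C21 hydroxyl). If the seco acid oligomerises or will not close, the order of the last two bond formations is inverted. Alkyne 36 is esterified intermolecularly at its only free hydroxyl with acid 42 (2,4,6-Cl3C6H2COCl, Et3N, DMAP, toluene, rt) to give the chloroenyne ester F4. The ring is then closed at C7–C8 by an intramolecular Sonogashira coupling (Pd(PPh3)4, CuI, n-BuNH2, benzene, syringe-pump addition, 1 mM). This detour sets out from 36 (with 42), bypasses 43 and 44, and comes back to the route at 45.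

Step 30 (double semireduction inside the unprotected macrocycle). If the reduction stalls at an enyne or over-reduces, the alkynes are reduced before ring closure, on the open chain. Seco acid 43 is treated with the Zn(Cu/Ag) couple in MeOH/H2O/THF to give the (2E,4Z,6Z,8Z,12Z,14Z)-hexaenoic seco acid F5. This is lactonised at room temperature under Shiina conditions (2-methyl-6-nitrobenzoic anhydride, DMAP, CH2Cl2, high dilution) to the tetrasilylated hexaene macrolactone F6. The buffered fluoride conditions of step 29 then remove the four silyl groups. This detour sets out from 43, bypasses 45 and 47, and comes back to the route at 48.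

**Further compounds**
F1 | step 14 | (1R,2R,3S,8R)-1-(TBSO)-3-(PMBO)-2,8-dimethyl-1-[3-(TIPSO)phenyl]-10-(trimethylsilyl)dec-9-yn-5-one | C[Si](C)(C)C#C[C@H](C)CCC(=O)C[C@@H]([C@@H](C)[C@@H](O[Si](C)(C)C(C)(C)C)c1cccc(O[Si](C(C)C)(C(C)C)C(C)C)c1)OCc1ccc(OC)cc1
F2 | step 14 | (1R,2R,3S,5S,8R)-1-(TBSO)-3-(PMBO)-2,8-dimethyl-1-[3-(TIPSO)phenyl]-10-(trimethylsilyl)dec-9-yn-5-ol | C[Si](C)(C)C#C[C@H](C)CC[C@H](O)C[C@@H]([C@@H](C)[C@@H](O[Si](C)(C)C(C)(C)C)c1cccc(O[Si](C(C)C)(C(C)C)C(C)C)c1)OCc1ccc(OC)cc1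
F3 | step 14 | (1R,2R,3S,5S,8R)-1,5-bis(TBSO)-3-(PMBO)-2,8-dimethyl-1-[3-(TIPSO)phenyl]-10-(trimethylsilyl)dec-9-yne | C[Si](C)(C)C#C[C@H](C)CC[C@H](O[Si](C)(C)C(C)(C)C)C[C@@H]([C@@H](C)[C@@H](O[Si](C)(C)C(C)(C)C)c1cccc(O[Si](C(C)C)(C(C)C)C(C)C)c1)OCc1ccc(OC)cc1
F4 | step 28 | (1R,2R,3S,5S,8R,9Z,11Z,13R)-1,5,13-tris(TBSO)-2,8,12-trimethyl-1-[3-(TIPSO)phenyl]hexadeca-9,11-dien-15-yn-3-yl (2E,6Z)-7-chloro-2-methylhepta-2,6-dien-4-ynoate | C#CC[C@@H](O[Si](C)(C)C(C)(C)C)/C(C)=C\C=C/[C@H](C)CC[C@H](O[Si](C)(C)C(C)(C)C)C[C@@H]([C@@H](C)[C@@H](O[Si](C)(C)C(C)(C)C)c1cccc(O[Si](C(C)C)(C(C)C)C(C)C)c1)OC(=O)/C(C)=C/C#C/C=C\Cl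
F5 | step 30 | (2E,4Z,6Z,8Z,11R,12Z,14Z,16R,19S,21S,22R,23R)-11,19,23-tris(TBSO)-21-hydroxy-2,12,16,22-tetramethyl-23-[3-(TIPSO)phenyl]tricosa-2,4,6,8,12,14-hexaenoic acid | OC(=O)/C(C)=C/C=C\C=C/C=C\C[C@@H](O[Si](C)(C)C(C)(C)C)/C(C)=C\C=C/[C@H](C)CC[C@H](O[Si](C)(C)C(C)(C)C)C[C@@H]([C@@H](C)[C@@H](O[Si](C)(C)C(C)(C)C)c1cccc(O[Si](C(C)C)(C(C)C)C(C)C)c1)O
F6 | step 30 | (3E,5Z,7Z,9Z,12R,13Z,15Z,17R,20S,22S)-12,20-bis(TBSO)-22-{(1R,2R)-1-(TBSO)-1-[3-(TIPSO)phenyl]propan-2-yl}-3,13,17-trimethyl-1-oxacyclodocosa-3,5,7,9,13,15-hexaen-2-one | C/C1=C/C=C\[C@H](C)CC[C@H](O[Si](C)(C)C(C)(C)C)C[C@@H]([C@@H](C)[C@@H](O[Si](C)(C)C(C)(C)C)c2cccc(O[Si](C(C)C)(C(C)C)C(C)C)c2)OC(=O)/C(C)=C/C=C\C=C/C=C\C[C@H]1O[Si](C)(C)C(C)(C)C
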